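# Proposed synthesis of 2-hydroxy-2-(2-methoxy-4-methylphenyl)propane-1,3-diyl bis(2-methylpropanoate) (14)

Numbering used throughout: **1** ethyl 3-methylbut-2-enoate, **2** diethyl oxalate, **3** potassium dienolate from 1 and 2, **4** 4-methyl-2-oxo-2H-pyran-6-carboxylic acid, **5** 4-methyl-2H-pyran-2-one, **6** 2-chloro-1,1-dimethoxyethane, **7** 2,2-dimethyl-1,3-dioxan-5-one, **8** lithium methoxyacetylide, **9** lithium alkoxide from 8 and 7, **10** silylated methoxyalkyne, **11** bridged lactone cycloadduct, **12** protected arene, **13** triol, **14** target.

## Analysis of the target

Compound 14 is an achiral 1,2,4-trisubstituted benzene: ring carbon C1 carries a fully substituted carbinol carbon, C2 a methoxy group and C4 a methyl group, so the ring oxygen is ortho to the side chain and meta to the methyl. The carbinol carbon bears a free tertiary hydroxyl and two identical CH2O-isobutyryl arms, so it is not a stereocentre and no stereocontrol is needed. Two sensitivities shape the endgame: the primary esters sit β to a free tertiary hydroxyl, so base invites acyl migration and hydrolysis, and the tertiary C–O bond is benzylic to a ring activated by ortho-OMe and para-Me, so strong acid invites ionisation and dehydration. The difficulty is the crowded junction between the quaternary carbinol and an ortho-substituted ring, at a position that electrophilic substitution of a meta-cresyl methyl ether does not favour, since that goes para to oxygen. The plan rests on the C1–C2 edge of the ring: these two neighbouring carbons, carrying the carbinol and OMe, are read as the two carbons of a 1-methoxyalkyne that already holds the carbinol. Ring carbons C3 to C6, with only the C4 methyl, are read as the diene carbons of pyrone 5, whose lactone unit is expelled.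

## Retrosynthetic reasoning

**14 to 13.** The two acyl C–O bonds of the esters are cut last. This keeps the base- and acid-labile esters away from every other operation. The forward reaction must acylate the two primary hydroxyls of 13 and leave the tertiary benzylic hydroxyl alone, which its steric shielding (ortho-substituted ring on one side, fully substituted carbon itself) should secure.

**13 to 12.** The triol is masked as a 1,3-dioxane acetal across the two primary oxygens and a silyl ether on the tertiary oxygen. Both masks come off under weak aqueous acid in one operation. They are chosen because they are inert to the neutral heating of the ring-forming step and because the silyl ether shuts down propargylic rearrangement in the precursor.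

**12 to 5 and 10 (through 11).** The arene bonds C2–C3 and C1–C6 are cut. This is preferred to any cut at the aryl–carbinol bond because no bond then has to be formed at a hindered ortho-substituted arene position, and because both heteroatom-bearing ring carbons sit in one small piece (10) and the methyl in the other (5). The forward reaction is a [4+2] cycloaddition of the alkyne across C3 and C6 of the pyrone to give 11, followed by cycloreversion in which the lactone bridge leaves as a small gaseous molecule. The aromatic oxidation level is therefore reached without an oxidant. The step must deliver one regioisomer: OMe next to pyrone C3.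

**10 to 7 and 8 (through 9), and 8 to 6.** The bond between the alkyne carbon and the carbinol carbon is cut, together with the O–Si bond. The fully substituted centre is thereby made as a 1,2-addition of a slim sp-hybridised nucleophile (8) to the unhindered ketone 7, the easiest way to build it. Trapping of alkoxide 9 in the same flask avoids handling a free tertiary propargylic alcohol next to an alkynyl ether. Acetylide 8 is generated from chloroacetal 6 by two eliminations and a deprotonation with an amide base.

**5 to 4 to 3 to 1 and 2.** The pyrone is opened at the lactone C–O bond and cut at the bond between the γ-carbon of 1 and an oxalyl carbon of 2. The forward sequence is a γ-selective Claisen condensation to dienolate 3, lactonisation with ester hydrolysis to acid 4, and decarboxylation to 5. The methyl of 5 is the untouched second methyl of 1.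

## Alternatives that were turned down

Alternative 1: ring oxygen installed by hydroxyl-directed C–H silylation.
- Disconnection: the aryl C2–O bond. The oxygen is put last onto a para-tolyl carbinol that already carries both ester arms.
- Forward key step: the hydrosilyl ether 2-[(diethylsilyl)oxy]-2-(4-methylphenyl)propane-1,3-diyl bis(2-methylpropanoate) A2 cyclises under the catalyst [Ir(cod)OMe]2 A3 with a phenanthroline ligand and an alkene as hydrogen acceptor. This forms the aryl C–Si bond and closes the five-membered ring of (1,1-diethyl-6-methyl-1,3-dihydro-2,1-benzoxasilole-3,3-diyl)dimethanediyl bis(2-methylpropanoate) A1. Tamao–Fleming oxidation would give 2-hydroxy-2-(2-hydroxy-4-methylphenyl)propane-1,3-diyl bis(2-methylpropanoate) A4, and O-methylation of the phenol would give 14.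
- For: the reaction type is established for tertiary benzylic alcohols. The two ortho positions of the para-tolyl ring are equivalent, so there is no regiochemical question. The carbinol comes from a para-tolyl organometallic and 7. On precedent this alternative is stronger than the chosen route.
- Against: oxidation of the aryl–silicon bond needs peroxide with base or fluoride, and the phenol methylation needs base. Both would be run on A1 and A4, where two primary esters sit β to a tertiary alkoxide and close to a phenoxide, so acyl migration and ester loss are the expected side reactions. Moving the acylation after the oxidation costs extra protecting-group steps. The count is about seven to eight steps.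
- Comparison: the chosen route offers a two-step, base-free endgame and brings the ring oxygen in already methylated. Its single uncertain step comes early, on cheap material.

Alternative 2: three-component carbene trapping at the carbinol carbon.
- Disconnection: the carbinol C–OH bond and one carbinol–CH2 bond.
- Forward key step: tert-butyl 2-diazo-2-(2-methoxy-4-methylphenyl)acetate A6 is decomposed by Rh2(OAc)4 A9 in the presence of water A8 and formaldehyde A7. The carbene forms an oxonium ylide with A8, which is trapped in an aldol-type step by A7. The product is racemic tert-butyl 2,3-dihydroxy-2-(2-methoxy-4-methylphenyl)propanoate A5. The stereocentre of A5 disappears when the ester is reduced to the second CH2OH arm, giving 13.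
- For: it is the most convergent assembly of the carbinol and is short, about five steps from an arylacetic ester. Three-component trapping of this kind is known for aryl diazoacetates. On step count it is equal or slightly better.
- Against: the ortho-methoxy group of A6 offers the carbene two intramolecular exits, C–H insertion into the OCH3 group (five-membered ring) and ylide formation at the ether oxygen. In the aqueous medium A7 is largely hydrated and is a weak trap, so plain O–H insertion should compete. A hydride reduction of a hindered tert-butyl ester is still needed.
- Comparison: Alternative 2 stacks two chemoselectivity problems and a redox step. The chosen route has one uncertain step, in which electronic and steric effects point to the same regioisomer, and needs no redox adjustment.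

Alternative 3: two-directional double silylmethyl addition to an aryl ester.
- Disconnection: both bonds from the carbinol carbon to the CH2 arms.
- Forward key step: the ester methyl 2-methoxy-4-methylbenzoate A11 is treated with an excess of the organocerium reagent prepared from [(isopropoxydimethylsilyl)methyl]magnesium chloride A12 and CeCl3 A13, so that both arms add in one flask. The product is 2-(2-methoxy-4-methylphenyl)-1,3-bis(isopropoxydimethylsilyl)propan-2-ol A10. Tamao–Fleming oxidation of both C–Si bonds would give 13.
- For: it is the shortest route, three steps to 14 from A11, has no regiochemical question and uses only known reaction types. On step economy and precedent it is stronger than the chosen route.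
- Against: A10 is a tertiary, electron-rich benzylic alcohol with silicon β on both sides. That is the ideal substrate for Peterson elimination to an allylsilane, under the Lewis-acidic addition and work-up and again under the fluoride and base of the oxidation. The second addition to the ortho-methoxy ketone intermediate is also hindered.
- Comparison: in the chosen route the tertiary oxygen is never β to silicon, the triol stays masked until a weak-acid step, and the arene pattern is set by construction, so ring analogues follow from other pyrones.

Key step: step 4

Remark on the chemistry: 14 has no stereocentre, so stereodescriptors appear only for enolate geometries and for the transient racemic cycloadduct 11. Pyrone 5 is assumed not to be a reliable catalogue compound and is made in two steps.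

## Route

Step 1
Reactants: 1 ethyl 3-methylbut-2-enoate; 2 diethyl oxalate
Product: 4 4-methyl-2-oxo-2H-pyran-6-carboxylic acid, via potassium dienolate of diethyl 3-methyl-5-oxohex-2-enedioate 3 (not isolated)
Conditions: KOEt (1.0 equiv), Et2O/EtOH, 0 °C to rt; solvent removed; conc. aq. HCl, 100 °C
Reagents that add atoms: water, O
Why: Vinylogous Claisen condensation: the extended enolate of 1 is acylated at its γ-carbon by non-enolisable 2 and the product is drained off as the stabilised dienolate 3. In hot concentrated HCl the enol oxygen of the Z isomer (the C2=C3 geometry of the hexenedioate equilibrates through the dienolate and enol) lactonises onto the unsaturated ester and the remaining ethyl ester is hydrolysed, the classical way to 2-pyrone-6-carboxylic acids.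

Step 2
Reactants: 4 4-methyl-2-oxo-2H-pyran-6-carboxylic acid
Product: 5 4-methyl-2H-pyran-2-one
Conditions: Cu powder, neat, 250–300 °C, reduced pressure, product distilled out as formed
Reagents that add atoms: none
Why: Copper-mediated thermal protodecarboxylation of a carboxylic acid on the oxygen-bearing sp2 carbon of the pyrone, the same type as the decarboxylation of furan-2-carboxylic and other pyronecarboxylic acids. The volatile pyrone should leave the hot zone as it forms.

Step 3
Reactants: 6 2-chloro-1,1-dimethoxyethane; 7 2,2-dimethyl-1,3-dioxan-5-one
Product: 10 triethyl{[5-(methoxyethynyl)-2,2-dimethyl-1,3-dioxan-5-yl]oxy}silane, via lithium methoxyacetylide 8 (not isolated), via lithium 5-(methoxyethynyl)-2,2-dimethyl-1,3-dioxan-5-olate 9 (not isolated)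
Conditions: Et2NH, n-BuLi (3 equiv per 6), THF, 0 °C; 6 (1.2 equiv), 0 °C; 7 (1.0 equiv), −78 to −20 °C; Et3SiCl (3 equiv), −78 °C to rt; NaHCO3 work-up, Et3N-deactivated silica
Reagents that add atoms: chlorotriethylsilane, CC[Si](Cl)(CC)CC
Why: Three equivalents of LiNEt2 take 6 through loss of methoxide, loss of chloride and deprotonation to acetylide 8, which undergoes 1,2-addition to the unhindered ketone 7. O-silylation of alkoxide 9 in the same flask means that the free tertiary propargylic alcohol, prone to Meyer–Schuster rearrangement, is never handled. The chlorosilane is charged in excess because the LiOMe released from 6 is silylated as well.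

Step 4
Reactants: 5 4-methyl-2H-pyran-2-one; 10 triethyl{[5-(methoxyethynyl)-2,2-dimethyl-1,3-dioxan-5-yl]oxy}silane
Product: 12 triethyl{[5-(2-methoxy-4-methylphenyl)-2,2-dimethyl-1,3-dioxan-5-yl]oxy}silane, via bridged lactone cycloadduct 11 (not isolated)
Conditions: 5 (2 equiv), PhMe, BHT (cat.), base-washed sealed tube, 150–170 °C
Reagents that add atoms: none
Why: Proposed new method: the electron-rich methoxyalkyne 10 should add across C3 and C6 of pyrone 5 in an asynchronous [4+2] cycloaddition of inverse electron demand, in which the alkyne carbon remote from oxygen (the one carrying the dioxane) bonds first to the electrophilic C6 and the methoxy-bearing carbon then closes onto C3; the closest known reaction type is the thermal Diels–Alder/retro-Diels–Alder benzannulation of 2-pyrones with alkynes, ynamines and alkoxyalkynes included, which has not been shown for an unactivated 4-alkyl-2-pyrone paired with a hindered tertiary-propargylic alkynyl ether. The six-membered carbocycle is closed by this intermolecular cycloaddition, both new C–C bonds forming in one event, and the bridged lactone 11 then loses CO2 by cycloreversion, which aromatises the ring and makes the sequence irreversible. No stereocentre is set, because the two bridgehead centres of racemic 11 vanish when CO2 leaves. Regiochemistry is the only selectivity at stake, and both the polarisation (nucleophilic alkyne terminus to C6) and the sterics (the bulky dioxanyl end kept away from the C4 methyl) put OMe next to the former C3, that is meta to the methyl. A methyl alkynyl ether has no β-hydrogen for retro-ene loss of a ketene at this temperature, the silyl ether blocks Meyer–Schuster rearrangement, and the acetonide is inert to neutral heating.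

Step 5
Reactants: 12 triethyl{[5-(2-methoxy-4-methylphenyl)-2,2-dimethyl-1,3-dioxan-5-yl]oxy}silane
Product: 13 2-(2-methoxy-4-methylphenyl)propane-1,2,3-triol
Conditions: AcOH/THF/H2O (3:1:1), 45 °C
Reagents that add atoms: none
Why: Acid-catalysed hydrolysis of the 1,3-dioxane acetal and of the triethylsilyl ether in a weak, buffered acid. The two β-oxygens should disfavour ionisation of the tertiary benzylic C–O bond, and water as co-solvent returns the alcohol if ionisation occurs.

Step 6
Reactants: 13 2-(2-methoxy-4-methylphenyl)propane-1,2,3-triol
Product: 14 2-hydroxy-2-(2-methoxy-4-methylphenyl)propane-1,3-diyl bis(2-methylpropanoate)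
Conditions: i-PrCOCl (2.2 equiv), pyridine, CH2Cl2, 0 °C to rt
Reagents that add atoms: isobutyryl chloride, CC(C)C(=O)Cl
Why: Pyridine-mediated O-acylation with an acid chloride, chemoselective for the two primary hydroxyls. The tertiary benzylic hydroxyl, flanked by the ortho-substituted ring, should not acylate without a nucleophilic catalyst, and the weak base should not trigger acyl migration.

## Compound list

1 | ethyl 3-methylbut-2-enoate | CC(C)=CC(=O)OCC | starting material
2 | diethyl oxalate | CCOC(=O)C(=O)OCC | starting material
3 | potassium (2Z,4Z)-1,6-diethoxy-4-methyl-1,6-dioxohexa-2,4-dien-2-olate (potassium dienolate of diethyl 3-methyl-5-oxohex-2-enedioate; the geometry that cyclises is drawn) | CCOC(=O)/C([O-])=C/C(C)=C\C(=O)OCC.[K+] | intermediate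
4 | 4-methyl-2-oxo-2H-pyran-6-carboxylic acid | CC1=CC(=O)OC(C(=O)O)=C1 | intermediate
5 | 4-methyl-2H-pyran-2-one | CC1=CC(=O)OC=C1 | intermediate
6 | 2-chloro-1,1-dimethoxyethane | COC(CCl)OC | starting material
7 | 2,2-dimethyl-1,3-dioxan-5-one | CC1(C)OCC(=O)CO1 | starting material
8 | lithium methoxyacetylide (methoxyethynyllithium) | [Li]C#COC | intermediate
9 | lithium 5-(methoxyethynyl)-2,2-dimethyl-1,3-dioxan-5-olate | COC#CC1([O-])COC(C)(C)OC1.[Li+] | intermediate
10 | triethyl{[5-(methoxyethynyl)-2,2-dimethyl-1,3-dioxan-5-yl]oxy}silane | COC#CC1(O[Si](CC)(CC)CC)COC(C)(C)OC1 | intermediate
11 | 6-{2,2-dimethyl-5-[(triethylsilyl)oxy]-1,3-dioxan-5-yl}-5-methoxy-8-methyl-2-oxabicyclo[2.2.2]octa-5,7-dien-3-one (racemic; the (1S,4R) enantiomer is drawn, the two bridgeheads being tied to each other by the bicycle) | O=C1O[C@H]2C=C(C)[C@@H]1C(OC)=C2C3(O[Si](CC)(CC)CC)COC(C)(C)OC3 | intermediate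
12 | triethyl{[5-(2-methoxy-4-methylphenyl)-2,2-dimethyl-1,3-dioxan-5-yl]oxy}silane | COc1cc(C)ccc1C1(O[Si](CC)(CC)CC)COC(C)(C)OC1 | intermediate
13 | 2-(2-methoxy-4-methylphenyl)propane-1,2,3-triol | COc1cc(C)ccc1C(O)(CO)CO | intermediate
14 | 2-hydroxy-2-(2-methoxy-4-methylphenyl)propane-1,3-diyl bis(2-methylpropanoate) | COc1cc(C)ccc1C(O)(COC(=O)C(C)C)COC(=O)C(C)C | target

## Step count and least certain steps

Total: 6 steps. Longest linear sequence: 5 steps (steps 1, 2, 4, 5, 6); the alkyne branch is one step (step 3).

**Step 4 (key step, proposed new method).**
- Risk: the cycloaddition may fail to set in below the temperature at which the alkynyl ether decomposes by oligomerisation or by ionisation at the propargylic position. The pyrone is not electron-poor and the reacting alkyne terminus carries a fully substituted carbon. Erosion of regiocontrol is the second risk.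
- Fallback by known chemistry, setting out from 7 and coming back at 13: commercial 1-bromo-2-methoxy-4-methylbenzene F1 undergoes bromine–lithium exchange with n-BuLi in THF at −78 °C to give (2-methoxy-4-methylphenyl)lithium F2. This adds to ketone 7 to give, after aqueous work-up, 5-(2-methoxy-4-methylphenyl)-2,2-dimethyl-1,3-dioxan-5-ol F3. Aqueous acetic acid then removes the acetonide and gives 13, from which step 6 follows.

**Step 3.**
- Risk: incomplete O-silylation of the hindered tertiary alkoxide 9 in a flask that also holds LiOMe and Et2NH, followed by acid-triggered rearrangement of unsilylated carbinol during isolation. Enolisation of 7 by residual amide is the second risk.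
- Fallback, setting out from 7 and coming back at 10: (E)-1,2-dichloro-1-methoxyethene F4, made from trichloroethylene and NaOMe, is treated with two equivalents of n-BuLi (deprotonation, loss of LiCl, chlorine–lithium exchange). This generates 8 free of amine and methoxide. Addition of 7 gives 9, which is trapped with Et3SiOTf to give 10.

**Step 5.**
- Risk: the hindered tertiary silyl ether may hydrolyse much more slowly than the acetonide. Forcing it with stronger acid would risk ionisation of the benzylic C–O bond and dehydration.
- Fallback, setting out from 12 and coming back at 14: the acid treatment is stopped after acetonide cleavage to give 2-(2-methoxy-4-methylphenyl)-2-[(triethylsilyl)oxy]propane-1,3-diol F5. Acylation with i-PrCOCl, pyridine and DMAP gives 2-(2-methoxy-4-methylphenyl)-2-[(triethylsilyl)oxy]propane-1,3-diyl bis(2-methylpropanoate) F6. HF·pyridine in THF then removes the silyl group under non-basic conditions and gives 14.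

**Step 2.**
- Risk: sublimation and charring of the acid before decarboxylation, and loss of the volatile pyrone.
- Fallback, setting out from 1 and coming back at 5: condensation of 1 with ethyl formate and NaH in Et2O (the same γ-selective Claisen logic) gives, as its sodium enolate, ethyl (2Z)-3-methyl-5-oxopent-2-enoate F7. On acidification with HCl and warming this lactonises directly to 5, so no carboxyl group has to be removed.

## Further compounds

F1 | step 4 | 1-bromo-2-methoxy-4-methylbenzene | COc1cc(C)ccc1Br
F2 | step 4 | (2-methoxy-4-methylphenyl)lithium | [Li]c1ccc(C)cc1OC
F3 | step 4 | 5-(2-methoxy-4-methylphenyl)-2,2-dimethyl-1,3-dioxan-5-ol | COc1cc(C)ccc1C1(O)COC(C)(C)OC1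
F4 | step 3 | (E)-1,2-dichloro-1-methoxyethene | CO/C(Cl)=C\Cl
F5 | step 5 | 2-(2-methoxy-4-methylphenyl)-2-[(triethylsilyl)oxy]propane-1,3-diol | COc1cc(C)ccc1C(CO)(CO)O[Si](CC)(CC)CC
F6 | step 5 | 2-(2-methoxy-4-methylphenyl)-2-[(triethylsilyl)oxy]propane-1,3-diyl bis(2-methylpropanoate) | COc1cc(C)ccc1C(COC(=O)C(C)C)(COC(=O)C(C)C)O[Si](CC)(CC)CC
F7 | step 2 | ethyl (2Z)-3-methyl-5-oxopent-2-enoate | CCOC(=O)/C=C(C)\CC=O
A1 | alternative 1 | (1,1-diethyl-6-methyl-1,3-dihydro-2,1-benzoxasilole-3,3-diyl)dimethanediyl bis(2-methylpropanoate) | Cc1ccc2c(c1)[Si](CC)(CC)OC2(COC(=O)C(C)C)COC(=O)C(C)C
A2 | alternative 1 | 2-[(diethylsilyl)oxy]-2-(4-methylphenyl)propane-1,3-diyl bis(2-methylpropanoate) | Cc1ccc(cc1)C(O[SiH](CC)CC)(COC(=O)C(C)C)COC(=O)C(C)C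
A3 | alternative 1 | [Ir(cod)OMe]2, di-μ-methoxobis(cycloocta-1,5-diene)diiridium | C[O-].C[O-].[Ir+].[Ir+].C1=CCCC=CCC1.C1=CCCC=CCC1
A4 | alternative 1 | 2-hydroxy-2-(2-hydroxy-4-methylphenyl)propane-1,3-diyl bis(2-methylpropanoate) | Cc1ccc(c(O)c1)C(O)(COC(=O)C(C)C)COC(=O)C(C)C
A5 | alternative 2 | tert-butyl 2,3-dihydroxy-2-(2-methoxy-4-methylphenyl)propanoate (racemic) | COc1cc(C)ccc1C(O)(CO)C(=O)OC(C)(C)C
A6 | alternative 2 | tert-butyl 2-diazo-2-(2-methoxy-4-methylphenyl)acetate | COc1cc(C)ccc1C(=[N+]=[N-])C(=O)OC(C)(C)C
A7 | alternative 2 | formaldehyde | C=O
A8 | alternative 2 | water | O
A9 | alternative 2 | Rh2(OAc)4, dirhodium tetraacetate | CC(=O)[O-].CC(=O)[O-].CC(=O)[O-].CC(=O)[O-].[Rh+2].[Rh+2]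
A10 | alternative 3 | 2-(2-methoxy-4-methylphenyl)-1,3-bis(isopropoxydimethylsilyl)propan-2-ol | COc1cc(C)ccc1C(O)(C[Si](C)(C)OC(C)C)C[Si](C)(C)OC(C)C
A11 | alternative 3 | methyl 2-methoxy-4-methylbenzoate | COC(=O)c1ccc(C)cc1OC
A12 | alternative 3 | [(isopropoxydimethylsilyl)methyl]magnesium chloride | CC(C)O[Si](C)(C)C[Mg]Cl
A13 | alternative 3 | CeCl3, cerium trichloride | [Ce+3].[Cl-].[Cl-].[Cl-]
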